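**Plan**
- Retrosynthetic cuts: the benzylic C–OH bond of target 10 goes back through aldehyde 9 to the two C–OMe bonds of acetal 8. Those two bonds are cut to the methyl group of 2,3,6-tribromo-4-methylphenol 3, and the C2–Br and C6–Br bonds are cut last to reach 3-bromo-4-methylphenol 1.
- Forward order: the benzene ring is bought intact and no ring is formed. The sequence is double ortho-bromination, anodic CH3 to CH(OMe)2, acetal hydrolysis, hydride reduction.
- Enabling feature: the carbon that ends as CH2OH sits on ring carbon C4, para to the phenolic oxygen on C1, and both carbons ortho to that oxygen (C2, C6) carry bromine. Two-electron oxidation of the phenoxide can therefore give a para-quinone methide whose exocyclic carbon takes up methanol.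
- Stereochemistry: the target has no stereocentre and no stereogenic double bond, so nothing has to be controlled.

Key step: step 2

Remark: 3-bromo-4-methylphenol 1 is assumed to be a catalogue compound. The phenol is left unprotected throughout, because its phenoxide is the species the anode oxidises.

**Route**

Step 1
Reactants: 1 3-bromo-4-methylphenol; 2 bromine
Product: 3 2,3,6-tribromo-4-methylphenol
Conditions: Br2 (2.05 equiv), AcOH, 15–20 °C, dark; aq. NaHSO3 quench
Reagents that add atoms: bromine, BrBr
Why: Electrophilic aromatic bromination in which the hydroxyl group directs to its two free ortho carbons C2 and C6 (the para carbon carries the methyl group, C5 is meta to the hydroxyl), and any ipso adduct at C4 should be returned to the phenol by the HBr that accumulates.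

Step 2
Reactants: 3 2,3,6-tribromo-4-methylphenol; 4 methanol
Product: 8 2,3,6-tribromo-4-(dimethoxymethyl)phenol, via quinone methide 5 (not isolated), via benzylic methyl ether 6 (not isolated), via methoxy quinone methide 7 (not isolated)
Conditions: graphite anode, Pt cathode, undivided cell, NaOMe (2 equiv), MeOH (0.05 M in 3), constant current 10 mA/cm2, about 4.2 F/mol, 20 °C; solid NH4Cl quench
Reagents that add atoms: methanol, CO
Why: The sodium phenoxide of 3 gives up two electrons at graphite (through the phenoxyl radical) and a benzylic proton to methoxide, forming para-quinone methide 5; methanol adds 1,6 to the exocyclic carbon and re-aromatises the ring to ether 6, whose phenoxide runs through the same sequence via 7 to acetal 8, while the cathode reduces methanol to hydrogen and methoxide and so keeps the medium basic. The closest known reaction type is the anodic benzylic methoxylation of 4-methylphenols and 4-methylanisoles to benzaldehyde dimethyl acetals. No ring is closed and no stereocentre arises; the step forms the two benzylic C–O bonds. It needs chemoselectivity for benzylic proton loss over methanol capture at ring carbon C4 (a 4-methoxy dienone) and over O–C coupling of two phenoxyl radicals, and free methoxide, bromine on both ortho carbons, the further bromine on C3 next to C4, high dilution and a steady current should provide it. The charge is held near 4 F/mol because the acetal C–H is lost far less readily than a methyl or methylene C–H, and the aryl bromides should be spared because hydrogen evolution at platinum sets in well before C–Br reduction.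

Step 3
Reactants: 8 2,3,6-tribromo-4-(dimethoxymethyl)phenol
Product: 9 2,3,5-tribromo-4-hydroxybenzaldehyde
Conditions: 1 M aq. HCl, THF, 20 °C
Reagents that add atoms: water, O
Why: Acid-catalysed acetal hydrolysis, eased by the para-hydroxyl group that stabilises the oxocarbenium ion, under conditions that leave aryl bromides and the phenol untouched.

Step 4
Reactants: 9 2,3,5-tribromo-4-hydroxybenzaldehyde
Product: 10 2,3,6-tribromo-4-(hydroxymethyl)phenol
Conditions: NaBH4 (1.5 equiv), THF/EtOH, 0 to 20 °C; aq. NH4Cl, then citric acid to pH 5, cold
Reagents that add atoms: none
Why: Borohydride reduction of an aryl aldehyde to the primary alcohol, in which the three bromines keep the carbonyl electrophilic although the phenol is deprotonated, aryl bromides are inert to NaBH4, and a cold, weakly acidic work-up avoids ionising the new benzylic C–O bond.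

**Compound list**
1 | 3-bromo-4-methylphenol | Cc1ccc(O)cc1Br | starting material
2 | bromine | BrBr | starting material
3 | 2,3,6-tribromo-4-methylphenol | Cc1cc(Br)c(O)c(Br)c1Br | intermediate
4 | methanol | CO | starting material
5 | 2,3,6-tribromo-4-methylidenecyclohexa-2,5-dien-1-one (quinone methide, formed in the flask) | C=C1C=C(Br)C(=O)C(Br)=C1Br | intermediate
6 | 2,3,6-tribromo-4-(methoxymethyl)phenol (formed in the flask) | COCc1cc(Br)c(O)c(Br)c1Br | intermediate
7 | (E)-2,3,6-tribromo-4-(methoxymethylidene)cyclohexa-2,5-dien-1-one (formed in the flask; E isomer drawn, methoxy turned away from the C3 bromine, geometry without consequence for 8) | CO/C=C1\C=C(Br)C(=O)C(Br)=C1Br | intermediate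
8 | 2,3,6-tribromo-4-(dimethoxymethyl)phenol | COC(OC)c1cc(Br)c(O)c(Br)c1Br | intermediate
9 | 2,3,5-tribromo-4-hydroxybenzaldehyde | O=Cc1cc(Br)c(O)c(Br)c1Br | intermediate
10 | 2,3,6-tribromo-4-(hydroxymethyl)phenol | OCc1cc(Br)c(O)c(Br)c1Br | target

**Count**
Total steps: 4. Longest linear sequence: 4 steps (1 to 3 to 8 to 9 to 10).

**Steps most likely to fail**

Step 2 (anodic oxidation). The oxidised phenol may be diverted before the benzylic proton is lost. Possible diversions are O–C coupling of two phenoxyl radicals to aryloxy dienones, capture of methanol at ring carbon C4, and oxidation beyond the acetal level. The fallback sets out from 3 and rejoins the route at 10. Acetylation (Ac2O, pyridine, 20 °C) should give 2,3,6-tribromo-4-methylphenyl acetate F1, in which the ester blocks ring and ipso bromination and keeps the phenol from quenching radical chains. Wohl–Ziegler bromination (NBS 1.05 equiv, AIBN, PhCF3, 80 °C) should then give 2,3,6-tribromo-4-(bromomethyl)phenyl acetate F2. Treatment with K2CO3 in dilute aqueous acetone at 0 to 20 °C removes the acetate, the freed phenoxide expels bromide, and water adds to the resulting quinone methide 5. Careful acidification to pH 5 would deliver 10 directly, bypassing 8 and 9.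

Step 1 (dibromination). Entry of the second bromine at the crowded C2 position, between the hydroxyl group and the C3 bromine, may be slow. Ipso attack at C4 may then compete and leave a mixture of under- and over-brominated material. The fallback sets out from 1 and rejoins at 3. Excess Br2 (3.3 equiv) in aqueous AcOH buffered with NaOAc at 0 to 10 °C should drive everything to racemic 2,3,4,6-tetrabromo-4-methylcyclohexa-2,5-dien-1-one F3. Aqueous NaHSO3 at 0 °C then reduces the C4–Br bond, so the dienone collapses to phenol 3.

Step 4 (reduction). Hydride addition to the phenoxide-deactivated aldehyde may be sluggish. The benzylic oxygen may then be lost through a quinone methide, either by deoxygenation back to the methyl compound or by ether formation during work-up. The fallback sets out from 9 and rejoins at 10. Masking the phenol (MOMCl, iPr2NEt, CH2Cl2, 0 to 20 °C) should give 2,3,5-tribromo-4-(methoxymethoxy)benzaldehyde F4, which can no longer form a phenoxide. NaBH4 in MeOH at 0 °C should then give [2,3,5-tribromo-4-(methoxymethoxy)phenyl]methanol F5. Dilute HCl (2 M) in THF/water at 20 to 40 °C removes the methoxymethyl group and releases 10.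

**Further compounds**
F1 | step 2 | 2,3,6-tribromo-4-methylphenyl acetate | CC(=O)Oc1c(Br)cc(C)c(Br)c1Br
F2 | step 2 | 2,3,6-tribromo-4-(bromomethyl)phenyl acetate | CC(=O)Oc1c(Br)cc(CBr)c(Br)c1Br
F3 | step 1 | 2,3,4,6-tetrabromo-4-methylcyclohexa-2,5-dien-1-one (racemic) | CC1(Br)C=C(Br)C(=O)C(Br)=C1Br
F4 | step 4 | 2,3,5-tribromo-4-(methoxymethoxy)benzaldehyde | COCOc1c(Br)cc(C=O)c(Br)c1Br
F5 | step 4 | [2,3,5-tribromo-4-(methoxymethoxy)phenyl]methanol | COCOc1c(Br)cc(CO)c(Br)c1Br
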